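The numbers of this flask were drawn at random within sensible limits; no experiment stands behind them.

The vessel is closed and stirred, and the electrophile in it has two exits: the nucleophile, which the free base must first release from its protonated form, and its own dimerisation.

the same everywhere: electrophile 33 mM; protonated nucleophile 1.10 equiv; time 2.0 min

| charge | free base |
|---|---|
| elm | 2.00 equiv |
| birch | 4.00 equiv |

    electrophile + nucleophile → acid set free + target (k1 = 3.29 L mol⁻¹ s⁻¹)
    nucleophile + acid set free ⇌ protonated nucleophile, settled at all times (K2 = 820 L mol⁻¹)
    acid set free + free base ⇌ salt of the base (K3 = 3200 L mol⁻¹, k3 = 7.76 L mol⁻¹ s⁻¹)
    2 electrophile → homo dimer (k4 = 0.592 L mol⁻¹ s⁻¹)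

- part of the electrophile that has reacted at the end, elm
- part of the electrophile that has reacted at the end, birch
- what raising the equivalents of free base from its lowest to its highest value here does to the part of the electrophile that has reacted (changes below 5 percentage points count as none) (it falls / it rises / no change)

We reckon the small thing, the unreacted fraction of the charge, and work in fractions of the electrophile charge throughout.

1. Dimerisation by itself leaves a fraction 17.6% at the asked time. Step 1 takes electrophile on top of that, so this is a ceiling on the remainder: elm has reacted at least 82.4%.
2. For the other extreme we use the clearing number, the pseudo-first-order rate of step 1 times the run time, with free nucleophile held at a steady fraction b of the charge. The remainder is then exp(-N), dimer loss not counted. With the whole nucleophile charge free the number is 14.3, and we expect the real flask between that extreme and the ceiling.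
3. To place it, we assume 0.5 of the charge has become target. The acid to be held is then 1.60, which we count wholly as salt of the base, although the protonated nucleophile keeps a part of it, and 0.600 remains as nucleophile and protonated nucleophile together. With step 3 taken at balance, the exchange constant between the two bases is 3.90. The free-base-to-salt ratio in elm is 0.250, which gives b = 0.296.
4. So N = 3.86 in elm, and reacted is 97.9%.
5. In birch the ratio is 1.50, b is 0.512 and N is 6.68, so reacted is 99.9%.
6. The gap is 2 percentage points, less than 5 points, so we commit to no change.

The forecast gives 98.8% for elm and 99.7% for birch, with no change, holding that “both runs finish essentially complete”. Our elm figure is lower than its, and for birch the two figures lie 0.17 points apart.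

The simulation gives 98.5% for elm and 99.5% for birch, with no change, a shift of 0.98 points.

With the nucleophile read at the end, 0.269 of the charge in elm and 0.362 in birch, the clearing numbers are 3.51 and 4.72, while the remainders correspond to 4.21 and 5.30. In elm, step 1 used electrophile at 0.51 of the rate of dimerisation just after the start, and at the asked time the ratio is higher, at 50.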